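**Plan**

- The C40 polyene is cut at C11=C12 and C11'=C12' (two Wittig reactions) into a C10 dialdehyde, the ε-ring C15 phosphonium salt and the acetylenic 3-hydroxy C15 phosphonium salt.
- In the hydroxylated ring the quaternary C1 is allylic to the tetrasubstituted C5=C6 bond and bonded to C2. With a temporary carboxyl group on C2, the unit HO2C–C2–C1–C6=C5 is a γ,δ-unsaturated acid, so the ring is opened at C1–C2 (retro-Ireland–Claisen) to a six-membered lactone with its ring oxygen on C5 and an exocyclic C6=C1Me2 group carrying the alkyne on C6.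
- The lactone is cut at C5–C6 (vinyllithium plus methyl ketone) and at C6–C7 (Sonogashira coupling of a gem-dibromoalkene).
- Forward: the side-chain bromide and the keto ester give the lactone; the rearrangement closes the carbocycle and sets C1, C5=C6 and the C6 alkyne together; the carboxyl helper is removed by radical decarboxylation; salt formation and two Wittig couplings follow (ε-ring end first).
- Stereochemistry: C3 (R) comes from an (R)-3-silyloxyglutarate half-ester and is never touched; C6' (R) comes from (R)-α-ionone; 9E comes from the E-enynol; the other E bonds come from thermodynamic control in the salt and Wittig steps; both carbinol epimers of the lactone converge.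

Key step: step 5

Assumption: compounds 1, 3, 5, 18 and 21 are taken as purchasable in the stated configuration (5 as the statin-type (R) half-ester, 18 as enantiopure (R)-α-ionone).

**Route**

Step 1
Reactants: 1 (E)-3-methylpent-2-en-4-yn-1-ol
Product: 2 tert-butyl(dimethyl){[(2E)-3-methylpent-2-en-4-yn-1-yl]oxy}silane
Conditions: TBSCl, imidazole, DMF, 0 °C → rt
Reagents that add atoms: tert-butyldimethylsilyl chloride, CC(C)(C)[Si](C)(C)Cl
Why: Silyl ether formation masks the primary hydroxyl for the organolithium, enolate and radical steps and leaves the E double bond and the terminal alkyne untouched.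

Step 2
Reactants: 2 tert-butyl(dimethyl){[(2E)-3-methylpent-2-en-4-yn-1-yl]oxy}silane; 3 1,1-dibromo-2-methylprop-1-ene
Product: 4 {[(2E)-6-bromo-3,7-dimethylocta-2,6-dien-4-yn-1-yl]oxy}(tert-butyl)dimethylsilane
Conditions: 3 in excess, Pd(PPh3)4 (cat.), CuI (cat.), i-Pr2NH, toluene, rt → 40 °C
Reagents that add atoms: none
Why: Sonogashira coupling, in which zerovalent palladium inserts into one C–Br bond of the gem-dibromide used in excess, while the remaining bromide of 4 sits on a more hindered, fully substituted carbon without a vinylic hydrogen, so a second coupling or elimination should not compete.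

Step 3
Reactants: 5 (3R)-3-{[tert-butyl(dimethyl)silyl]oxy}-5-methoxy-5-oxopentanoic acid
Product: 7 methyl (3R)-3-{[tert-butyl(dimethyl)silyl]oxy}-5-oxohexanoate, via acid chloride 6 (not isolated)
Conditions: (COCl)2, DMF (cat.), CH2Cl2, 0 °C; then Me2CuLi, Et2O, −78 °C
Reagents that add atoms: lithium dimethylcuprate, [Li+].C[Cu-]C
Why: Acid chloride formation followed by cuprate acylation stops at the methyl ketone because dialkylcuprates do not add to ketones or esters at −78 °C, and the silyloxy stereocentre takes no part.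

Step 4
Reactants: 4 {[(2E)-6-bromo-3,7-dimethylocta-2,6-dien-4-yn-1-yl]oxy}(tert-butyl)dimethylsilane; 7 methyl (3R)-3-{[tert-butyl(dimethyl)silyl]oxy}-5-oxohexanoate
Product: 10 (4R,6RS)-4-{[tert-butyl(dimethyl)silyl]oxy}-6-[(6E)-8-{[tert-butyl(dimethyl)silyl]oxy}-2,6-dimethylocta-2,6-dien-4-yn-3-yl]-6-methyloxan-2-one, via vinyllithium 8 (not isolated), via lithium alkoxide 9 (not isolated)
Conditions: 4, t-BuLi (2 equiv), Et2O/THF, −78 °C; then 7 premixed with anhydrous CeCl3, THF, −78 → 0 °C; AcOH quench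
Reagents that add atoms: none
Why: Bromine–lithium exchange gives the α-alkynyl vinyllithium 8, which should undergo 1,2-addition to the ketone through its lithiated sp2 carbon (the distal alkyne carbon is substituted and an enyne is favoured over a butatriene) with CeCl3 suppressing enolisation, after which alkoxide 9 closes the δ-lactone by intramolecular transesterification; the new carbinol centre is left uncontrolled because it becomes sp2 in step 5.

Step 5
Reactants: 10 (4R,6RS)-4-{[tert-butyl(dimethyl)silyl]oxy}-6-[(6E)-8-{[tert-butyl(dimethyl)silyl]oxy}-2,6-dimethylocta-2,6-dien-4-yn-3-yl]-6-methyloxan-2-one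
Product: 13 (1RS,6R)-6-{[tert-butyl(dimethyl)silyl]oxy}-3-[(3E)-5-{[tert-butyl(dimethyl)silyl]oxy}-3-methylpent-3-en-1-yn-1-yl]-2,2,4-trimethylcyclohex-3-ene-1-carboxylic acid, via silyl ketene acetal 11 (not isolated), via trimethylsilyl ester 12 (not isolated)
Conditions: LiN(i-Pr)2, Me3SiCl/Et3N (premixed), THF, −78 °C → rt; solvent exchange to toluene, 100 °C; then H2O/THF, rt
Reagents that add atoms: none
Why: Deprotonation at the lactone α-carbon and O-silylation give ketene acetal 11, whose C=C(OSi)–O–C–C=C array undergoes a concerted suprafacial [3,3]-sigmatropic shift that forms the C1–C2 bond of the carotenoid ring as the lactone C5–O bond breaks; the closest known reaction type is the Ireland–Claisen rearrangement of alkenyl lactone enolates to carbocycles. The cyclohexene closes in a sigmatropic mode through a boat-like transition state in which lactone and rearranging array form a bicyclo[2.2.2]octane-like arrangement, the only geometry a six-membered lactone allows, and this delivers the quaternary C1, the endocyclic tetrasubstituted C5=C6 bond and the alkyne on C6 in one event. The only new stereocentre, the carboxyl-bearing C2, is set by the face of the ketene acetal on which the axial alkenyl group sits, so each carbinol epimer of 10 should give one C2 epimer; because C5 becomes sp2 here and C2 becomes CH2 in step 6, both epimers converge on one compound, and the (R)-silyloxy centre is untouched. Regioselectivity is enforced by the tether, since only the isopropylidene terminus can reach the α-carbon and the alkyne sits on the central carbon of the allyl unit. Chemoselectivity against β-elimination of silanolate from the enolate and against ionisation of the tertiary allylic C–O bond is secured by in situ silylation at −78 °C and by a non-polar, amine-buffered medium for the thermal stage.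

Step 6
Reactants: 13 (1RS,6R)-6-{[tert-butyl(dimethyl)silyl]oxy}-3-[(3E)-5-{[tert-butyl(dimethyl)silyl]oxy}-3-methylpent-3-en-1-yn-1-yl]-2,2,4-trimethylcyclohex-3-ene-1-carboxylic acid
Product: 15 tert-butyl{[(1R)-4-[(3E)-5-{[tert-butyl(dimethyl)silyl]oxy}-3-methylpent-3-en-1-yn-1-yl]-3,5,5-trimethylcyclohex-3-en-1-yl]oxy}dimethylsilane, via thiohydroxamate ester 14 (not isolated)
Conditions: N-hydroxypyridine-2-thione, DCC, DMAP (cat.), CH2Cl2, 0 °C, dark; then t-BuSH (large excess), visible light, 0–10 °C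
Reagents that add atoms: none
Why: Barton reductive decarboxylation, in which the thiohydroxamate ester fragments to CO2 and the secondary C2 radical, which the excess thiol should trap by hydrogen transfer faster than it can attack the neighbouring ring double bond; this removes the helper and the temporary C2 stereocentre, so both epimers of 13 give one compound.

Step 7
Reactants: 15 tert-butyl{[(1R)-4-[(3E)-5-{[tert-butyl(dimethyl)silyl]oxy}-3-methylpent-3-en-1-yn-1-yl]-3,5,5-trimethylcyclohex-3-en-1-yl]oxy}dimethylsilane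
Product: 16 (1R)-4-[(3E)-5-hydroxy-3-methylpent-3-en-1-yn-1-yl]-3,5,5-trimethylcyclohex-3-en-1-ol
Conditions: Bu4NF, AcOH (buffer), THF, 0 °C → rt
Reagents that add atoms: none
Why: Fluoride-mediated silyl ether cleavage, buffered with acetic acid, frees both hydroxyls without base-induced isomerisation of the enyne.

Step 8
Reactants: 16 (1R)-4-[(3E)-5-hydroxy-3-methylpent-3-en-1-yn-1-yl]-3,5,5-trimethylcyclohex-3-en-1-ol
Product: 17 {(2E)-5-[(4R)-4-hydroxy-2,6,6-trimethylcyclohex-1-en-1-yl]-3-methylpent-2-en-4-yn-1-yl}triphenylphosphonium bromide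
Conditions: Ph3P·HBr, MeOH/CH2Cl2, rt; crystallisation
Reagents that add atoms: triphenylphosphine hydrobromide, c1ccc(cc1)[PH+](c1ccccc1)c1ccccc1.[Br-]
Why: Phosphonium salt formation from an allylic alcohol by acid-mediated ionisation and substitution, in which only the primary allylic hydroxyl ionises and triphenylphosphine captures the delocalised cation at the unhindered primary terminus, while the secondary ring hydroxyl is inert and the E salt is purified by crystallisation.

Step 9
Reactants: 18 (3E)-4-[(1R)-2,6,6-trimethylcyclohex-2-en-1-yl]but-3-en-2-one ((R)-α-ionone)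
Product: 19 (1E,3RS)-3-methyl-1-[(1R)-2,6,6-trimethylcyclohex-2-en-1-yl]penta-1,4-dien-3-ol
Conditions: CH2=CHMgBr, THF, −20 → 0 °C; H2O
Reagents that add atoms: vinylmagnesium bromide, C=C[Mg]Br
Why: Grignard 1,2-addition to the enone carbonyl is faster than γ-deprotonation, so the ring stereocentre is retained, and the uncontrolled tertiary carbinol centre is destroyed in step 10.

Step 10
Reactants: 19 (1E,3RS)-3-methyl-1-[(1R)-2,6,6-trimethylcyclohex-2-en-1-yl]penta-1,4-dien-3-ol
Product: 20 {(2E,4E)-3-methyl-5-[(1R)-2,6,6-trimethylcyclohex-2-en-1-yl]penta-2,4-dien-1-yl}triphenylphosphonium bromide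
Conditions: Ph3P·HBr, MeOH, 0 °C → rt; crystallisation
Reagents that add atoms: triphenylphosphine hydrobromide, c1ccc(cc1)[PH+](c1ccccc1)c1ccccc1.[Br-]
Why: Acid-mediated allylic transposition to the phosphonium salt (ionisation to the pentadienyl cation and capture by triphenylphosphine at the primary terminus) should give the conjugated 9'E salt as the thermodynamic isomer, and the ring stereocentre is not part of the cation.

Step 11
Reactants: 20 {(2E,4E)-3-methyl-5-[(1R)-2,6,6-trimethylcyclohex-2-en-1-yl]penta-2,4-dien-1-yl}triphenylphosphonium bromide; 21 (2E,4E,6E)-2,7-dimethylocta-2,4,6-trienedial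
Product: 22 (2E,4E,6E,8E,10E,12E)-2,7,11-trimethyl-13-[(1R)-2,6,6-trimethylcyclohex-2-en-1-yl]trideca-2,4,6,8,10,12-hexaenal
Conditions: 21 in excess, NaOMe, MeOH/CH2Cl2, 0 °C → rt; then heptane, reflux
Reagents that add atoms: none
Why: Wittig olefination of one aldehyde of the symmetrical dialdehyde, used in excess to suppress double condensation, gives an E/Z mixture at the new C11'=C12' bond that should equilibrate on heating to the all-E aldehyde because the hindered 11'Z isomer is thermally labile.

Step 12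
Reactants: 17 {(2E)-5-[(4R)-4-hydroxy-2,6,6-trimethylcyclohex-1-en-1-yl]-3-methylpent-2-en-4-yn-1-yl}triphenylphosphonium bromide; 22 (2E,4E,6E,8E,10E,12E)-2,7,11-trimethyl-13-[(1R)-2,6,6-trimethylcyclohex-2-en-1-yl]trideca-2,4,6,8,10,12-hexaenal
Product: 23 (3R,6'R)-7,8-didehydro-β,ε-caroten-3-ol (all-E)
Conditions: NaOMe, MeOH/CH2Cl2, −10 °C → rt, dark; then heptane, reflux; crystallisation
Reagents that add atoms: none
Why: Wittig olefination forms the C11=C12 bond with the free hydroxyl tolerated by methoxide, and the hindered 11Z isomer should convert thermally to the all-E target without iodine or light so that the 9E geometry next to the alkyne is kept.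

**Compound list**

1 | (E)-3-methylpent-2-en-4-yn-1-ol | C#C/C(C)=C/CO | starting material
2 | tert-butyl(dimethyl){[(2E)-3-methylpent-2-en-4-yn-1-yl]oxy}silane | C#C/C(C)=C/CO[Si](C)(C)C(C)(C)C | intermediate
3 | 1,1-dibromo-2-methylprop-1-ene | CC(C)=C(Br)Br | starting material
4 | {[(2E)-6-bromo-3,7-dimethylocta-2,6-dien-4-yn-1-yl]oxy}(tert-butyl)dimethylsilane | CC(C)=C(Br)C#C/C(C)=C/CO[Si](C)(C)C(C)(C)C | intermediate
5 | (3R)-3-{[tert-butyl(dimethyl)silyl]oxy}-5-methoxy-5-oxopentanoic acid | COC(=O)C[C@H](O[Si](C)(C)C(C)(C)C)CC(=O)O | starting material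
6 | methyl (3S)-3-{[tert-butyl(dimethyl)silyl]oxy}-5-chloro-5-oxopentanoate | COC(=O)C[C@H](O[Si](C)(C)C(C)(C)C)CC(Cl)=O | intermediate
7 | methyl (3R)-3-{[tert-butyl(dimethyl)silyl]oxy}-5-oxohexanoate | COC(=O)C[C@H](O[Si](C)(C)C(C)(C)C)CC(C)=O | intermediate
8 | [(6E)-8-{[tert-butyl(dimethyl)silyl]oxy}-2,6-dimethylocta-2,6-dien-4-yn-3-yl]lithium | [Li]C(=C(C)C)C#C/C(C)=C/CO[Si](C)(C)C(C)(C)C | intermediate
9 | lithium alkoxide of methyl (3R,5RS)-3-{[tert-butyl(dimethyl)silyl]oxy}-5-hydroxy-5-[(6E)-8-{[tert-butyl(dimethyl)silyl]oxy}-2,6-dimethylocta-2,6-dien-4-yn-3-yl]hexanoate | COC(=O)C[C@H](O[Si](C)(C)C(C)(C)C)CC(C)(O[Li])C(=C(C)C)C#C/C(C)=C/CO[Si](C)(C)C(C)(C)C | intermediate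
10 | (4R,6RS)-4-{[tert-butyl(dimethyl)silyl]oxy}-6-[(6E)-8-{[tert-butyl(dimethyl)silyl]oxy}-2,6-dimethylocta-2,6-dien-4-yn-3-yl]-6-methyloxan-2-one | O=C1C[C@H](O[Si](C)(C)C(C)(C)C)CC(C)(O1)C(=C(C)C)C#C/C(C)=C/CO[Si](C)(C)C(C)(C)C | intermediate
11 | trimethylsilyl ketene acetal of 10 ((2RS,4R)-4-silyloxy-2-methyl-2-alkenyl-6-(trimethylsilyloxy)-3,4-dihydro-2H-pyran) | C[Si](C)(C)OC1=C[C@H](O[Si](C)(C)C(C)(C)C)CC(C)(O1)C(=C(C)C)C#C/C(C)=C/CO[Si](C)(C)C(C)(C)C | intermediate
12 | trimethylsilyl ester of 13 | CC1=C(C#C/C(C)=C/CO[Si](C)(C)C(C)(C)C)C(C)(C)C(C(=O)O[Si](C)(C)C)[C@H](O[Si](C)(C)C(C)(C)C)C1 | intermediate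
13 | (1RS,6R)-6-{[tert-butyl(dimethyl)silyl]oxy}-3-[(3E)-5-{[tert-butyl(dimethyl)silyl]oxy}-3-methylpent-3-en-1-yn-1-yl]-2,2,4-trimethylcyclohex-3-ene-1-carboxylic acid | CC1=C(C#C/C(C)=C/CO[Si](C)(C)C(C)(C)C)C(C)(C)C(C(=O)O)[C@H](O[Si](C)(C)C(C)(C)C)C1 | intermediate
14 | 2-thioxopyridin-1(2H)-yl ester of 13 | CC1=C(C#C/C(C)=C/CO[Si](C)(C)C(C)(C)C)C(C)(C)C(C(=O)ON2C=CC=CC2=S)[C@H](O[Si](C)(C)C(C)(C)C)C1 | intermediate
15 | tert-butyl{[(1R)-4-[(3E)-5-{[tert-butyl(dimethyl)silyl]oxy}-3-methylpent-3-en-1-yn-1-yl]-3,5,5-trimethylcyclohex-3-en-1-yl]oxy}dimethylsilane | CC1=C(C#C/C(C)=C/CO[Si](C)(C)C(C)(C)C)C(C)(C)C[C@H](O[Si](C)(C)C(C)(C)C)C1 | intermediate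
16 | (1R)-4-[(3E)-5-hydroxy-3-methylpent-3-en-1-yn-1-yl]-3,5,5-trimethylcyclohex-3-en-1-ol | CC1=C(C#C/C(C)=C/CO)C(C)(C)C[C@H](O)C1 | intermediate
17 | {(2E)-5-[(4R)-4-hydroxy-2,6,6-trimethylcyclohex-1-en-1-yl]-3-methylpent-2-en-4-yn-1-yl}triphenylphosphonium bromide | CC1=C(C#C/C(C)=C/C[P+](c2ccccc2)(c2ccccc2)c2ccccc2)C(C)(C)C[C@H](O)C1.[Br-] | intermediate
18 | (3E)-4-[(1R)-2,6,6-trimethylcyclohex-2-en-1-yl]but-3-en-2-one ((R)-α-ionone) | CC1=CCCC(C)(C)[C@H]1/C=C/C(C)=O | starting material
19 | (1E,3RS)-3-methyl-1-[(1R)-2,6,6-trimethylcyclohex-2-en-1-yl]penta-1,4-dien-3-ol | CC1=CCCC(C)(C)[C@H]1/C=C/C(C)(O)C=C | intermediate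
20 | {(2E,4E)-3-methyl-5-[(1R)-2,6,6-trimethylcyclohex-2-en-1-yl]penta-2,4-dien-1-yl}triphenylphosphonium bromide | CC1=CCCC(C)(C)[C@H]1/C=C/C(C)=C/C[P+](c2ccccc2)(c2ccccc2)c2ccccc2.[Br-] | intermediate
21 | (2E,4E,6E)-2,7-dimethylocta-2,4,6-trienedial | O=C/C(C)=C/C=C/C=C(\C)C=O | starting material
22 | (2E,4E,6E,8E,10E,12E)-2,7,11-trimethyl-13-[(1R)-2,6,6-trimethylcyclohex-2-en-1-yl]trideca-2,4,6,8,10,12-hexaenal | CC1=CCCC(C)(C)[C@H]1/C=C/C(C)=C/C=C/C(C)=C/C=C/C=C(\C)C=O | intermediate
23 | (3R,6'R)-7,8-didehydro-β,ε-caroten-3-ol, all-E | CC1=CCCC(C)(C)[C@H]1/C=C/C(C)=C/C=C/C(C)=C/C=C/C=C(C)/C=C/C=C(\C)C#CC1=C(C)C[C@@H](O)CC1(C)C | target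

**Count**

Total steps: 12. Longest linear sequence: 8 steps (steps 1, 2, 4, 5, 6, 7, 8, 12).

**Steps most likely to fail**

Step 5. The lactone enolate may lose silanolate by β-elimination before it is silylated, the tertiary allylic C–O bond may ionise on heating, or the boat transition state may be too slow because the migrating terminus is fully substituted. The fallback sets out from 2 and returns at 15, taking the ring from the chiral pool instead of closing it. Commercial (4R,6R)-4-hydroxy-2,2,6-trimethylcyclohexanone would be silylated (TBSCl, imidazole, DMF) to (4R,6R)-4-{[tert-butyl(dimethyl)silyl]oxy}-2,2,6-trimethylcyclohexan-1-one F1. Alkyne 2 would be deprotonated (n-BuLi, THF, −78 °C) to the lithium acetylide F2, which adds to the ketone of F1 to give the tertiary propargylic alcohol F3. Dehydration (POCl3, pyridine, or Burgess reagent) towards the conjugated, more substituted position would then give 15.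

Step 4. The delocalised vinyllithium may react through its distal alkyne carbon to give a cumulene, it may act as a base on the methyl ketone, or the silyl group may move from the secondary oxygen to the new alkoxide before lactonisation. The fallback sets out from 3 and 7, uses 2, and returns at 10; it reverses the order of bond formation. Bromine–lithium exchange on 3 (n-BuLi, THF/Et2O/pentane, −105 °C) would give 1-bromo-1-lithio-2-methylprop-1-ene F4, a localised carbenoid with no ambident character. Addition to 7 gives the lithium alkoxide F5, which lactonises to (4R,6RS)-6-(1-bromo-2-methylprop-1-en-1-yl)-4-{[tert-butyl(dimethyl)silyl]oxy}-6-methyloxan-2-one F6. Sonogashira coupling of F6 with 2 (Pd(t-Bu3P)2, CuI, i-Pr2NH, 50 °C) would then give 10.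

Step 6. The C2 radical may cyclise onto the adjacent ring double bond and reopen with ring contraction (a 1,2-vinyl shift), or thiyl radicals may add to the enyne. The fallback sets out from 13 and returns at 16; it removes the carboxyl by an ionic path and resets C3 by reagent control. Desilylation (Bu4NF, THF) would give (1RS,6R)-6-hydroxy-3-[(3E)-5-hydroxy-3-methylpent-3-en-1-yn-1-yl]-2,2,4-trimethylcyclohex-3-ene-1-carboxylic acid F7. Dess–Martin oxidation of both hydroxyls gives the β-keto acid aldehyde F8, which loses CO2 on gentle warming to give (2E)-3-methyl-5-(2,6,6-trimethyl-4-oxocyclohex-1-en-1-yl)pent-2-en-4-ynal F9. CBS reduction with the (S)-oxazaborolidine and catecholborane (toluene, −78 °C) would reduce the aldehyde and, if the neopentyl-type C2 side acts as the larger group, should give the (R)-carbinol, leading to 16; this selectivity would have to be checked.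

**Further compounds**

F1 | step 5 | (4R,6R)-4-{[tert-butyl(dimethyl)silyl]oxy}-2,2,6-trimethylcyclohexan-1-one | C[C@@H]1C[C@@H](O[Si](C)(C)C(C)(C)C)CC(C)(C)C1=O
F2 | step 5 | [(3E)-5-{[tert-butyl(dimethyl)silyl]oxy}-3-methylpent-3-en-1-yn-1-yl]lithium | [Li]C#C/C(C)=C/CO[Si](C)(C)C(C)(C)C
F3 | step 5 | (1RS,4R,6R)-4-{[tert-butyl(dimethyl)silyl]oxy}-1-[(3E)-5-{[tert-butyl(dimethyl)silyl]oxy}-3-methylpent-3-en-1-yn-1-yl]-2,2,6-trimethylcyclohexan-1-ol | C[C@@H]1C[C@@H](O[Si](C)(C)C(C)(C)C)CC(C)(C)C1(O)C#C/C(C)=C/CO[Si](C)(C)C(C)(C)C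
F4 | step 4 | 1-bromo-1-lithio-2-methylprop-1-ene | [Li]C(Br)=C(C)C
F5 | step 4 | lithium alkoxide of methyl (3R,5RS)-6-bromo-3-{[tert-butyl(dimethyl)silyl]oxy}-5-hydroxy-5,7-dimethyloct-6-enoate | COC(=O)C[C@H](O[Si](C)(C)C(C)(C)C)CC(C)(O[Li])C(Br)=C(C)C
F6 | step 4 | (4R,6RS)-6-(1-bromo-2-methylprop-1-en-1-yl)-4-{[tert-butyl(dimethyl)silyl]oxy}-6-methyloxan-2-one | O=C1C[C@H](O[Si](C)(C)C(C)(C)C)CC(C)(O1)C(Br)=C(C)C
F7 | step 6 | (1RS,6R)-6-hydroxy-3-[(3E)-5-hydroxy-3-methylpent-3-en-1-yn-1-yl]-2,2,4-trimethylcyclohex-3-ene-1-carboxylic acid | CC1=C(C#C/C(C)=C/CO)C(C)(C)C(C(=O)O)[C@H](O)C1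
F8 | step 6 | (1RS)-2,2,4-trimethyl-3-[(3E)-3-methyl-5-oxopent-3-en-1-yn-1-yl]-6-oxocyclohex-3-ene-1-carboxylic acid | CC1=C(C#C/C(C)=C/C=O)C(C)(C)C(C(=O)O)C(=O)C1
F9 | step 6 | (2E)-3-methyl-5-(2,6,6-trimethyl-4-oxocyclohex-1-en-1-yl)pent-2-en-4-ynal | CC1=C(C#C/C(C)=C/C=O)C(C)(C)CC(=O)C1
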